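## Retrosynthetic overview

1. Target 10 ⇒ salicylaldehyde 9: the carboxyl comes from oxidation of a formyl group, so no carboxyl derivative ever sits next to a free side-chain hydroxyl and the dihydroisocoumarin lactone cannot form.
2. 9 ⇒ 7 ⇒ 5: chelation-controlled removal of the one O-methyl ortho to CHO; the CHO is put on by Vilsmeier–Haack formylation of the symmetric 3,5-dimethoxyaryl ring.
3. 5 ⇒ 4 + AcOH: the C2′–OAc bond and the only stereocentre are made together by an enantioselective anti-Markovnikov hydroacetoxylation of the styrene (metal-free chiral ion-pair photoredox catalysis).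
4. 4 ⇒ 1 + 2: the C1′=C2′ bond by Horner–Wadsworth–Emmons olefination.
5. Rings: none is formed; the benzene ring comes in with 1 and is only substituted.

Assumption: phosphonate 1 is taken as a catalogue compound, and the sense of induction of the new catalyst in step 2 must be fixed by experiment; the anion enantiomer that gives the (R)-acetate is used.

Catalyst for step 2 (Cat*): 9-mesityl-3,6-di-tert-butyl-10-phenylacridinium paired with a BINOL-derived imidodiphosphorimidate (IDPi) anion, made by salt metathesis of the acridinium tetrafluoroborate with the sodium IDPi salt.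

## Route

Step 1
Reactants: 1 diethyl (3,5-dimethoxybenzyl)phosphonate; 2 dodecanal
Product: 4 (E)-1,3-dimethoxy-5-(tridec-1-en-1-yl)benzene, via potassium phosphonate carbanion 3 (not isolated)
Conditions: KOtBu (1.1 equiv), THF, 0 °C; then 2 added slowly, 0 °C → rt
Reagents that add atoms: none
Why: Horner–Wadsworth–Emmons olefination of a semi-stabilised benzylic phosphonate anion with an aliphatic aldehyde gives the (E)-styrene, and no stereocentre is formed.

Step 2
Reactants: 4 (E)-1,3-dimethoxy-5-(tridec-1-en-1-yl)benzene
Product: 5 (R)-1-(3,5-dimethoxyphenyl)tridecan-2-yl acetate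
Conditions: AcOH (5 equiv), Cat* (3 mol%), PhSSPh (10 mol%), toluene/CH2Cl2 4:1 (0.05 M), 455 nm LEDs, −30 °C, Ar
Reagents that add atoms: acetic acid, CC(=O)O
Why: Proposed new method: enantioselective anti-Markovnikov hydroacetoxylation by chiral-counteranion photoredox organocatalysis, in which the excited acridinium oxidises the styrene to its radical cation, this is held in the non-polar medium as a contact ion pair inside the confined chiral IDPi anion so that acetic acid adds to C2 from one face only (attack on the C2 Re face gives R), forming the C–O bond and the stereocentre together, and the resulting benzylic radical takes a hydrogen atom from the thiol whose thiyl radical turns over the reduced acridine; the closest known reaction types are the racemic acridinium/thiol anti-Markovnikov addition of carboxylic acids to β-alkylstyrenes and chiral-anion-controlled reactions of styrene radical cations (cycloadditions, intramolecular hydroetherification).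

Step 3
Reactants: 5 (R)-1-(3,5-dimethoxyphenyl)tridecan-2-yl acetate
Product: 7 (R)-1-(2-formyl-3,5-dimethoxyphenyl)tridecan-2-yl acetate, via aryl iminium chloride 6 (not isolated)
Conditions: POCl3 (1.5 equiv), DMF, 0 → 70 °C; then ice–water, rt
Reagents that add atoms: N,N-dimethylformamide, CN(C)C=O; water, O
Why: Vilsmeier–Haack formylation attacks the position para to one methoxy and ortho to the other (C2 and C6 are equivalent by symmetry) in preference to the more crowded site between the two methoxy groups, and the secondary acetate and its stereocentre are inert to the chloroiminium reagent.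

Step 4
Reactants: 7 (R)-1-(2-formyl-3,5-dimethoxyphenyl)tridecan-2-yl acetate
Product: 9 (R)-1-(2-formyl-3-hydroxy-5-methoxyphenyl)tridecan-2-yl acetate, via aryloxydichloroborane 8 (not isolated)
Conditions: BCl3 (1.5 equiv), CH2Cl2, −78 → 0 °C; then H2O
Reagents that add atoms: none
Why: Chelation-directed Lewis-acid ether cleavage, in which boron bridges the formyl oxygen and the ortho methoxy oxygen so that chloride removes only that methyl group, leaving the para methoxy group, the acetate and the stereocentre untouched.

Step 5
Reactants: 9 (R)-1-(2-formyl-3-hydroxy-5-methoxyphenyl)tridecan-2-yl acetate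
Product: 10 2-[(2R)-2-(acetyloxy)tridecyl]-6-hydroxy-4-methoxybenzoic acid
Conditions: NaClO2 (3 equiv), NaH2PO4, 2-methyl-2-butene (20 equiv), t-BuOH/H2O, 0 °C → rt; cold work-up at pH 3
Reagents that add atoms: sodium chlorite, [Na+].[O-]Cl=O
Why: Pinnick oxidation by chlorous acid converts the aldehyde to the acid under mildly acidic buffered conditions that leave the acetate and the stereocentre alone, while the alkene scavenger removes hypochlorous acid before it can chlorinate the phenol ring.

## Compound list

1 | diethyl (3,5-dimethoxybenzyl)phosphonate | CCOP(=O)(Cc1cc(OC)cc(OC)c1)OCC | starting material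
2 | dodecanal | CCCCCCCCCCCC=O | starting material
3 | potassium (3,5-dimethoxyphenyl)(diethoxyphosphoryl)methanide | CCOP(=O)([CH-]c1cc(OC)cc(OC)c1)OCC.[K+] | intermediate
4 | (E)-1,3-dimethoxy-5-(tridec-1-en-1-yl)benzene | CCCCCCCCCCC/C=C/c1cc(OC)cc(OC)c1 | intermediate
5 | (R)-1-(3,5-dimethoxyphenyl)tridecan-2-yl acetate | CCCCCCCCCCC[C@H](Cc1cc(OC)cc(OC)c1)OC(C)=O | intermediate
6 | (R)-N-{[2-(2-acetoxytridecyl)-4,6-dimethoxyphenyl]methylidene}-N-methylmethanaminium chloride | CCCCCCCCCCC[C@H](Cc1cc(OC)cc(OC)c1C=[N+](C)C)OC(C)=O.[Cl-] | intermediate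
7 | (R)-1-(2-formyl-3,5-dimethoxyphenyl)tridecan-2-yl acetate | CCCCCCCCCCC[C@H](Cc1cc(OC)cc(OC)c1C=O)OC(C)=O | intermediate
8 | (R)-1-{3-[(dichloroboranyl)oxy]-2-formyl-5-methoxyphenyl}tridecan-2-yl acetate | CCCCCCCCCCC[C@H](Cc1cc(OC)cc(OB(Cl)Cl)c1C=O)OC(C)=O | intermediate
9 | (R)-1-(2-formyl-3-hydroxy-5-methoxyphenyl)tridecan-2-yl acetate | CCCCCCCCCCC[C@H](Cc1cc(OC)cc(O)c1C=O)OC(C)=O | intermediate
10 | 2-[(2R)-2-(acetyloxy)tridecyl]-6-hydroxy-4-methoxybenzoic acid | CCCCCCCCCCC[C@H](Cc1cc(OC)cc(O)c1C(=O)O)OC(C)=O | target

## Step count and risks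

Total step count: 5. Longest linear sequence: 5 steps (1 → 4 → 5 → 7 → 9 → 10).

The three steps most likely to fail:

Step 2 (the proposed new method). The risks are a low enantiomeric excess, radical-cation dimerisation of 4, and acid-catalysed Markovnikov addition. The fallback uses known chemistry, sets out from 4 and comes back at 5. Shi epoxidation of the (E)-alkene (D-fructose-derived ketone catalyst, Oxone, K2CO3, Bu4NHSO4, MeCN/dimethoxymethane/aqueous buffer, 0 °C) gives (2R,3R)-2-(3,5-dimethoxyphenyl)-3-undecyloxirane F1; trans-β-alkylstyrenes are a favourable substrate class for this organocatalyst. Hydrogenolysis (H2, Pd/C, EtOAc, rt) then cleaves only the benzylic C–O bond and leaves C2 untouched, giving (R)-1-(3,5-dimethoxyphenyl)tridecan-2-ol F2. Acetylation (Ac2O, pyridine, DMAP) returns to 5. This costs two extra steps.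

Step 3. The risks are formylation at the position between the two methoxy groups and slow reaction next to the branched side chain. The fallback sets out from 5 and comes back at 7. Bromination with NBS (MeCN, 0 °C), a smaller electrophile whose regioisomers are easy to separate, gives (R)-1-(2-bromo-3,5-dimethoxyphenyl)tridecan-2-yl acetate F3. Palladium-catalysed reductive carbonylation (Pd(OAc)2, di(1-adamantyl)-n-butylphosphine, CO/H2, TMEDA, toluene, 100 °C) then converts the bromide into aldehyde 7.

Step 5. The risks are ring chlorination of the electron-rich phenol and sluggish oxidation of the hydrogen-bonded salicylaldehyde. The fallback changes the order of events, sets out from 7 and comes back at 10. Pinnick oxidation of the non-phenolic aldehyde 7 gives (R)-2-(2-acetoxytridecyl)-4,6-dimethoxybenzoic acid F4. BCl3 (CH2Cl2, −78 → −20 °C) then removes the methyl group ortho to the carboxyl through the cyclic chloroboron salicylate (R)-1-(2-chloro-7-methoxy-4-oxo-4H-1,3,2-benzodioxaborinin-5-yl)tridecan-2-yl acetate F5, which is hydrolysed on cold aqueous work-up to 10. The low temperature is needed to avoid Lewis-acid-induced lactonisation.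

Further compounds

F1 | step 2 | (2R,3R)-2-(3,5-dimethoxyphenyl)-3-undecyloxirane | CCCCCCCCCCC[C@H]1O[C@@H]1c2cc(OC)cc(OC)c2
F2 | step 2 | (R)-1-(3,5-dimethoxyphenyl)tridecan-2-ol | CCCCCCCCCCC[C@H](Cc1cc(OC)cc(OC)c1)O
F3 | step 3 | (R)-1-(2-bromo-3,5-dimethoxyphenyl)tridecan-2-yl acetate | CCCCCCCCCCC[C@H](Cc1cc(OC)cc(OC)c1Br)OC(C)=O
F4 | step 5 | (R)-2-(2-acetoxytridecyl)-4,6-dimethoxybenzoic acid | CCCCCCCCCCC[C@H](Cc1cc(OC)cc(OC)c1C(=O)O)OC(C)=O
F5 | step 5 | (R)-1-(2-chloro-7-methoxy-4-oxo-4H-1,3,2-benzodioxaborinin-5-yl)tridecan-2-yl acetate | CCCCCCCCCCC[C@H](Cc1cc(OC)cc2OB(Cl)OC(=O)c12)OC(C)=O
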